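## Retrosynthetic overview

- **Feature:** C4 of pyranone ring C hangs on C4a of the hexasubstituted ring A, wedged between the oxygens on C5 and C8a. Acyl-transfer chemistry at C4 is therefore crowded. The same two ortho oxygens should make a rod-shaped aryl nitrile oxide at that carbon long-lived.
- **Late disconnections:** O5–H goes back to O5–Me by chelation-controlled cleavage. Ring C (O1–C2 closure, C4=O from water) goes back to an o-hydroxyaryl enaminone, and that to a 3,5-diarylisoxazole.
- **Key disconnection:** the isoxazole opens to the ring A nitrile oxide plus 2,4,5-trimethoxyphenylacetylene. The forward (3+2) step makes C3–C4 and a temporary C2–O bond.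
- **Building blocks:** the dipole comes from 1,2,3,4-tetramethoxybenzene through phenol, salicylaldehyde, benzyl ether and oxime. The alkyne comes from 2,4,5-trimethoxybenzaldehyde in one step.
- **Ring order:** rings A and B are bought intact, the temporary isoxazole forms in step 7, and ring C forms in step 9.

Key step: step 7

Assumption: the oxime is drawn E, the hydroximoyl chloride Z and the enaminone as its hydrogen-bonded Z form. None of these geometries reaches the target, which has no stereocentre.

## Route

**Step 1**
Reactants: 1 1,2,3,4-tetramethoxybenzene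
Product: 4 2,3,4,5-tetramethoxyphenol, via aryllithium 2 (not isolated), via dimethyl arylboronate 3 (not isolated)
Conditions: n-BuLi, TMEDA, THF, 0 °C to rt; B(OMe)3, −78 °C to rt; AcOH, 30% aq H2O2, 0 °C to rt
Reagents that add atoms: hydrogen peroxide, OO
Why: Directed ortho-metalation at one of the two equivalent free positions beside a methoxy group, followed by borylation and boronate oxidation (1,2-aryl shift to oxygen), can give only one regioisomer.

**Step 2**
Reactants: 4 2,3,4,5-tetramethoxyphenol
Product: 6 2-hydroxy-3,4,5,6-tetramethoxybenzaldehyde, via salicyl alcohol 5 (not isolated)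
Conditions: MgCl2 (anhydrous), Et3N, (CH2O)n, MeCN, reflux; 1 M HCl work-up
Reagents that add atoms: paraformaldehyde (as formaldehyde), C=O
Why: In the Casnati–Skattebøl ortho-formylation the magnesium phenoxide delivers formaldehyde to the only free ring carbon, which lies ortho to the OH, and a second formaldehyde accepts hydride from 5 in an Oppenauer-type transfer.

**Step 3**
Reactants: 6 2-hydroxy-3,4,5,6-tetramethoxybenzaldehyde; 7 benzyl bromide
Product: 8 2-(benzyloxy)-3,4,5,6-tetramethoxybenzaldehyde
Conditions: BnBr, K2CO3, DMF, 60 °C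
Reagents that add atoms: benzyl bromide 7, BrCc1ccccc1
Why: This is a Williamson etherification of the only acidic OH, and benzyl is chosen because it falls in the same hydrogenation that later opens the isoxazole.

**Step 4**
Reactants: 8 2-(benzyloxy)-3,4,5,6-tetramethoxybenzaldehyde
Product: 9 (E)-2-(benzyloxy)-3,4,5,6-tetramethoxybenzaldehyde oxime
Conditions: NH2OH·HCl, NaOAc, EtOH–H2O, reflux
Reagents that add atoms: hydroxylamine hydrochloride, NO.Cl
Why: This is an oxime condensation, and a formyl carbon still admits the small nitrogen nucleophile between two ortho alkoxy groups, where a ketone or ester would be sluggish.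

**Step 5**
Reactants: 9 (E)-2-(benzyloxy)-3,4,5,6-tetramethoxybenzaldehyde oxime
Product: 11 2-(benzyloxy)-3,4,5,6-tetramethoxybenzonitrile oxide, via hydroximoyl chloride 10 (not isolated)
Conditions: NCS, DMF, rt; extract into Et2O; Et3N, 0 °C; water wash, concentrate below 30 °C, use at once
Reagents that add atoms: none
Why: Aldoxime chlorination and 1,3-dehydrochlorination should be clean here because ring A has no C–H left for nuclear chlorination, and making the persistent dipole before the alkyne is present keeps the oxidant away from the electron-rich ring B and the triple bond.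

**Step 6**
Reactants: 12 2,4,5-trimethoxybenzaldehyde
Product: 13 1-ethynyl-2,4,5-trimethoxybenzene
Conditions: dimethyl (1-diazo-2-oxopropyl)phosphonate, K2CO3, MeOH, 0 °C to rt
Reagents that add atoms: dimethyl (1-diazo-2-oxopropyl)phosphonate, COP(=O)(OC)C(=[N+]=[N-])C(C)=O
Why: The Seyferth–Gilbert homologation in its Ohira–Bestmann form turns a non-enolisable aryl aldehyde into the terminal alkyne in one mild carbonate-mediated operation that leaves aryl methyl ethers alone.

**Step 7**
Reactants: 11 2-(benzyloxy)-3,4,5,6-tetramethoxybenzonitrile oxide; 13 1-ethynyl-2,4,5-trimethoxybenzene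
Product: 14 3-[2-(benzyloxy)-3,4,5,6-tetramethoxyphenyl]-5-(2,4,5-trimethoxyphenyl)isoxazole
Conditions: 13 in slight excess, toluene (about 1 M), 70 °C, N2
Reagents that add atoms: none
Why: The linear C≡N–O dipole of 11 and the triple bond of 13 combine in a concerted, asynchronous thermal (3+2) Huisgen cycloaddition, in which the dipole carbon bonds to the terminal alkyne carbon (the future C3–C4 bond) and the dipole oxygen bonds to the aryl-bearing carbon (the temporary C2–O bond). The closest known reaction type is the addition of mesitonitrile oxide or 2,6-dimethoxybenzonitrile oxide to phenylacetylene, which gives 3-aryl-5-phenylisoxazoles. The one new ring, the five-membered isoxazole, is closed intermolecularly with both new sigma bonds made in the same event, and no stereocentre arises. Two selectivities are needed: 3,5- over 3,4-regiochemistry is secured because the bulky 2,6-dialkoxyaryl-bearing dipole carbon meets the unsubstituted CH terminus, which also carries the larger HOMO coefficient of the electron-rich arylacetylene, and cycloaddition over self-reaction is secured by the O-benzyl and O-methyl groups that flank the dipole carbon and obstruct the C–C bond formation on which dimerisation depends. The temperature stays well below that at which hindered nitrile oxides rearrange, and all atoms of both partners end up in 14.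

**Step 8**
Reactants: 14 3-[2-(benzyloxy)-3,4,5,6-tetramethoxyphenyl]-5-(2,4,5-trimethoxyphenyl)isoxazole
Product: 15 (Z)-3-amino-3-(2-hydroxy-3,4,5,6-tetramethoxyphenyl)-1-(2,4,5-trimethoxyphenyl)prop-2-en-1-one
Conditions: H2 (1–3 atm), 10% Pd/C, EtOH–EtOAc, rt
Reagents that add atoms: none
Why: Catalytic hydrogenolysis cleaves both the weak isoxazole N–O bond and the benzylic C–O bond, while the resulting vinylogous amide, locked Z by its N–H···O=C hydrogen bond, and the aryl methyl ethers resist further reduction.

**Step 9**
Reactants: 15 (Z)-3-amino-3-(2-hydroxy-3,4,5,6-tetramethoxyphenyl)-1-(2,4,5-trimethoxyphenyl)prop-2-en-1-one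
Product: 17 5,6,7,8-tetramethoxy-2-(2,4,5-trimethoxyphenyl)-4H-chromen-4-one, via 1,3-diketone 16 (not isolated)
Conditions: 3 M aq HCl–EtOH, reflux
Reagents that add atoms: water, O
Why: Acid hydrolysis of the enaminone puts the C4 oxygen in place from water, and the single free phenol then attacks C2 and loses water (the cyclodehydration that ends a Baker–Venkataraman flavone synthesis), so only one six-membered closure is possible.

**Step 10**
Reactants: 17 5,6,7,8-tetramethoxy-2-(2,4,5-trimethoxyphenyl)-4H-chromen-4-one
Product: 19 Agehoustin E (5-hydroxy-6,7,8-trimethoxy-2-(2,4,5-trimethoxyphenyl)-4H-chromen-4-one), via dichloroboron chelate 18 (not isolated)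
Conditions: BCl3 (slight excess, 1 M in CH2Cl2), CH2Cl2, −78 to 0 °C; then H2O
Reagents that add atoms: none
Why: In this chelation-controlled aryl methyl ether cleavage boron binds C4=O and the peri O5, so chloride removes only that methyl group, which is the standard selective 5-O-demethylation of polymethoxyflavones, and water then breaks the chelate.

## Compound list

| No. | Name | SMILES | Role |
|---|---|---|---|
| 1 | 1,2,3,4-tetramethoxybenzene | COc1ccc(OC)c(OC)c1OC | starting material |
| 2 | (2,3,4,5-tetramethoxyphenyl)lithium | [Li]c1cc(OC)c(OC)c(OC)c1OC | intermediate |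
| 3 | dimethyl (2,3,4,5-tetramethoxyphenyl)boronate | COB(OC)c1cc(OC)c(OC)c(OC)c1OC | intermediate |
| 4 | 2,3,4,5-tetramethoxyphenol | COc1cc(O)c(OC)c(OC)c1OC | intermediate |
| 5 | 2-(hydroxymethyl)-3,4,5,6-tetramethoxyphenol (present as its magnesium salt) | COc1c(O)c(CO)c(OC)c(OC)c1OC | intermediate |
| 6 | 2-hydroxy-3,4,5,6-tetramethoxybenzaldehyde | COc1c(O)c(C=O)c(OC)c(OC)c1OC | intermediate |
| 7 | benzyl bromide | BrCc1ccccc1 | starting material |
| 8 | 2-(benzyloxy)-3,4,5,6-tetramethoxybenzaldehyde | COc1c(OCc2ccccc2)c(C=O)c(OC)c(OC)c1OC | intermediate |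
| 9 | (E)-2-(benzyloxy)-3,4,5,6-tetramethoxybenzaldehyde oxime | COc1c(OCc2ccccc2)c(/C=N/O)c(OC)c(OC)c1OC | intermediate |
| 10 | (Z)-2-(benzyloxy)-N-hydroxy-3,4,5,6-tetramethoxybenzimidoyl chloride | COc1c(OCc2ccccc2)c(/C(Cl)=N/O)c(OC)c(OC)c1OC | intermediate |
| 11 | 2-(benzyloxy)-3,4,5,6-tetramethoxybenzonitrile oxide | COc1c(OCc2ccccc2)c(C#[N+][O-])c(OC)c(OC)c1OC | intermediate |
| 12 | 2,4,5-trimethoxybenzaldehyde | COc1cc(OC)c(C=O)cc1OC | starting material |
| 13 | 1-ethynyl-2,4,5-trimethoxybenzene | C#Cc1cc(OC)c(OC)cc1OC | intermediate |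
| 14 | 3-[2-(benzyloxy)-3,4,5,6-tetramethoxyphenyl]-5-(2,4,5-trimethoxyphenyl)isoxazole | COc1cc(OC)c(-c2cc(-c3c(OCc4ccccc4)c(OC)c(OC)c(OC)c3OC)no2)cc1OC | intermediate |
| 15 | (Z)-3-amino-3-(2-hydroxy-3,4,5,6-tetramethoxyphenyl)-1-(2,4,5-trimethoxyphenyl)prop-2-en-1-one | N/C(=C\C(=O)c1cc(OC)c(OC)cc1OC)c1c(O)c(OC)c(OC)c(OC)c1OC | intermediate |
| 16 | 1-(2-hydroxy-3,4,5,6-tetramethoxyphenyl)-3-(2,4,5-trimethoxyphenyl)propane-1,3-dione | COc1cc(OC)c(C(=O)CC(=O)c2c(O)c(OC)c(OC)c(OC)c2OC)cc1OC | intermediate |
| 17 | 5,6,7,8-tetramethoxy-2-(2,4,5-trimethoxyphenyl)-4H-chromen-4-one | COc1cc(OC)c(-c2cc(=O)c3c(OC)c(OC)c(OC)c(OC)c3o2)cc1OC | intermediate |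
| 18 | 5-[(dichloroboranyl)oxy]-6,7,8-trimethoxy-2-(2,4,5-trimethoxyphenyl)-4H-chromen-4-one | COc1cc(OC)c(-c2cc(=O)c3c(OB(Cl)Cl)c(OC)c(OC)c(OC)c3o2)cc1OC | intermediate |
| 19 | Agehoustin E, 5-hydroxy-6,7,8-trimethoxy-2-(2,4,5-trimethoxyphenyl)-4H-chromen-4-one | COc1cc(OC)c(-c2cc(=O)c3c(O)c(OC)c(OC)c(OC)c3o2)cc1OC | target |

## Step count

Total step count: 10.
Longest linear sequence: 9 (steps 1–5 and 7–10). The alkyne branch is the single step 6.

## Steps most likely to fail

**Step 7.**
- **Risk:** the bimolecular addition of a doubly ortho-shielded dipole to a moderately reactive arylacetylene may be slow. Thermal rearrangement or self-condensation of the dipole could then consume it first. Regiocontrol could also erode if more heat is needed.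
- **Fallback:** it replaces the pericyclic union by a stepwise anionic one, sets out from 11 and comes back at 14.
- **Enolate addition:** purchased 2,4,5-trimethoxyacetophenone F1 is deprotonated with LDA in THF at −78 °C to lithium 1-(2,4,5-trimethoxyphenyl)ethen-1-olate F2. Its carbon adds to the dipole carbon of 11, and the resulting oximate oxygen closes onto the ketone.
- **Return to the route:** a quench with dilute HCl should give racemic 3-[2-(benzyloxy)-3,4,5,6-tetramethoxyphenyl]-5-(2,4,5-trimethoxyphenyl)-4,5-dihydroisoxazol-5-ol F3. TsOH in warm toluene then dehydrates it to 14.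
- **Basis:** this is the known reaction of aryl nitrile oxides with ketone enolates, and connectivity fixes the regiochemistry.

**Step 8.**
- **Risk:** the benzyl ether should fall quickly, but N–O cleavage in the twisted, hindered diarylisoxazole may stall as the amine product deactivates the catalyst. Forcing the hydrogenation could then over-reduce the enaminone.
- **Fallback:** it separates the two reductions, sets out from 14 and comes back at 15.
- **Debenzylation:** a brief hydrogenation over 10% Pd/C is stopped at 2,3,4,5-tetramethoxy-6-[5-(2,4,5-trimethoxyphenyl)isoxazol-3-yl]phenol F4.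
- **N–O cleavage:** the N–O bond is then broken by the metal-carbonyl-mediated reductive ring opening known for isoxazoles, using Mo(CO)6 in MeCN–H2O at reflux, to give 15.

**Step 10.**
- **Risk:** once O5 is freed and chelated, ether cleavage may run on to the neighbouring, buttressed O6 methyl group, so that single demethylation is hard to stop cleanly.
- **Fallback:** it gives up selective mono-cleavage for deliberate double cleavage and selective re-methylation, sets out from 17 and comes back at 19.
- **Double cleavage:** AlBr3 in MeCN, followed by warm dilute HCl to break the aluminium complex, takes 17 to 5,6-dihydroxy-7,8-dimethoxy-2-(2,4,5-trimethoxyphenyl)-4H-chromen-4-one F5.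
- **Re-methylation:** one equivalent of MeI with K2CO3 in acetone at rt methylates only the free 6-OH. The 5-OH is tied up in its hydrogen bond to C4=O and stays unreacted, which gives 19.

## Further compounds

F1 | step 7 | 2,4,5-trimethoxyacetophenone (purchased) | COc1cc(OC)c(C(C)=O)cc1OC
F2 | step 7 | lithium 1-(2,4,5-trimethoxyphenyl)ethen-1-olate | [Li+].C=C([O-])c1cc(OC)c(OC)cc1OC
F3 | step 7 | 3-[2-(benzyloxy)-3,4,5,6-tetramethoxyphenyl]-5-(2,4,5-trimethoxyphenyl)-4,5-dihydroisoxazol-5-ol (racemic) | COc1cc(OC)c(C2(O)CC(c3c(OCc4ccccc4)c(OC)c(OC)c(OC)c3OC)=NO2)cc1OC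
F4 | step 8 | 2,3,4,5-tetramethoxy-6-[5-(2,4,5-trimethoxyphenyl)isoxazol-3-yl]phenol | COc1cc(OC)c(-c2cc(-c3c(O)c(OC)c(OC)c(OC)c3OC)no2)cc1OC
F5 | step 10 | 5,6-dihydroxy-7,8-dimethoxy-2-(2,4,5-trimethoxyphenyl)-4H-chromen-4-one | COc1cc(OC)c(-c2cc(=O)c3c(O)c(O)c(OC)c(OC)c3o2)cc1OC
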